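Retrosynthetic cuts, in order: the three O–benzyl bonds (O5, O2', O4'); the aryl ether bond O1–C8a of pyranone ring C; C3–C4 (aldol, then oxidation); C2–C1' (aryllithium plus Weinreb amide); and C4–C4a (formylation of ring A).
Enabling feature: O1 is bonded to C8a, the ring-A carbon between the acyl-bearing C4a and the methoxylated C8. With bromine on that carbon and the other ortho oxygen (O5) capped, ring C can close in only one direction, which fixes the 5,7,8 pattern and excludes 5,6,7.
Forward: rings A and B are bought as benzenes and elaborated separately. Ring A takes three steps to a 2-bromo-6-benzyloxybenzaldehyde, and ring B takes five steps to an aryl methoxymethyl ketone.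
The halves are joined by a lithium aldol addition and oxidised to the 2-methoxy-1,3-diketone. Ring C, the only ring made, is closed by copper-catalysed enolate O-arylation, and hydrogenolysis ends the route.
Stereochemistry: the target has none. The two centres created in the aldol step are uncontrolled and are erased by the oxidation and the ring closure.

Key step: step 12

Remark: the target SMILES contains no stereocentre, stereogenic axis or E/Z element, so the request for a single enantiomer is met by the constitution alone.

Step 1
Reactants: 1 3-bromo-4,5-dimethoxybenzaldehyde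
Product: 3 3-bromo-4,5-dimethoxyphenol, via aryl formate 2 (not isolated)
Conditions: mCPBA, CH2Cl2, 0 °C to rt; then K2CO3 (cat.), MeOH, rt
Reagents that add atoms: 3-chloroperbenzoic acid (mCPBA), O=C(OO)c1cccc(Cl)c1
Why: Baeyer–Villiger oxidation, in which the para-methoxylated aryl group migrates from the Criegee adduct in preference to hydride, after which mild methanolysis removes the labile formate and leaves the bromide and methyl ethers alone.

Step 2
Reactants: 3 3-bromo-4,5-dimethoxyphenol
Product: 4 5-(benzyloxy)-1-bromo-2,3-dimethoxybenzene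
Conditions: BnBr, K2CO3, DMF, rt
Reagents that add atoms: benzyl bromide, BrCc1ccccc1
Why: Williamson ether synthesis on the single phenoxide, with benzyl chosen because it tolerates the Vilsmeier, enolate, periodinane and copper steps, blocks O5 during ring closure and leaves by hydrogenolysis at the end.

Step 3
Reactants: 4 5-(benzyloxy)-1-bromo-2,3-dimethoxybenzene
Product: 6 6-(benzyloxy)-2-bromo-3,4-dimethoxybenzaldehyde, via aryl iminium salt 5 (not isolated)
Conditions: POCl3 (2 equiv), DMF, 0 to 80 °C; then ice-water
Reagents that add atoms: N,N-dimethylformamide, CN(C)C=O; water, O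
Why: Vilsmeier–Haack formylation, an electrophilic substitution that should take C6 of 4 (ortho to OBn, para to the in-plane 3-methoxyl, next to Br) rather than C4 (wedged between OBn and OMe), the same para-over-ortho preference by which 1-bromo-3,5-dimethoxybenzene is formylated beside its bromine and 5-bromovanillin is brominated at C6.

Step 4
Reactants: 7 2,4-dihydroxybenzaldehyde
Product: 8 2,4-bis(benzyloxy)benzaldehyde
Conditions: BnBr (2.3 equiv), K2CO3, DMF, 60 °C
Reagents that add atoms: benzyl bromide, BrCc1ccccc1
Why: Double Williamson ether synthesis, in which warm DMF and excess carbonate suffice to alkylate even the 2-OH that is hydrogen-bonded to the aldehyde.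

Step 5
Reactants: 8 2,4-bis(benzyloxy)benzaldehyde
Product: 10 2,4-bis(benzyloxy)phenol, via aryl formate 9 (not isolated)
Conditions: mCPBA, CH2Cl2, 0 °C to rt; then K2CO3 (cat.), MeOH, rt
Reagents that add atoms: 3-chloroperbenzoic acid (mCPBA), O=C(OO)c1cccc(Cl)c1
Why: Baeyer–Villiger oxidation in which the aryl group, activated by ortho and para alkoxy donors, should migrate cleanly, followed by methanolysis of the formate, with the benzyl ethers inert to the peracid.

Step 6
Reactants: 10 2,4-bis(benzyloxy)phenol
Product: 11 2,4-bis(benzyloxy)-1-methoxybenzene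
Conditions: MeI, K2CO3, acetone, reflux
Reagents that add atoms: iodomethane, CI
Why: Williamson O-methylation of the only free phenol fixes what becomes the 5'-methoxyl.

Step 7
Reactants: 11 2,4-bis(benzyloxy)-1-methoxybenzene
Product: 12 1,5-bis(benzyloxy)-2-bromo-4-methoxybenzene
Conditions: NBS (1.0 equiv), MeCN, 0 °C, dark
Reagents that add atoms: N-bromosuccinimide, O=C1CCC(=O)N1Br
Why: Electrophilic aromatic bromination of a 1,2,4-trialkoxybenzene, which goes to C5 (para to the 2-OBn, ortho to the 4-OBn) because C3 is shielded by two benzyloxy groups and C6 is activated by one oxygen only, while polar solvent, low temperature and darkness suppress benzylic radical bromination.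

Step 8
Reactants: 13 methoxyacetyl chloride
Product: 14 N,2-dimethoxy-N-methylacetamide
Conditions: MeNH(OMe)·HCl, Et3N (2.2 equiv), CH2Cl2, 0 °C to rt
Reagents that add atoms: N,O-dimethylhydroxylamine hydrochloride, CNOC.Cl
Why: N-Acylation of the hydroxylamine by the acid chloride (Weinreb amide formation), a fast reaction in which the second equivalent of amine base frees the nucleophile from its salt.

Step 9
Reactants: 12 1,5-bis(benzyloxy)-2-bromo-4-methoxybenzene; 14 N,2-dimethoxy-N-methylacetamide
Product: 17 1-[2,4-bis(benzyloxy)-5-methoxyphenyl]-2-methoxyethan-1-one, via aryllithium 15 (not isolated), via tetrahedral lithium adduct 16 (not isolated)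
Conditions: n-BuLi (1.05 equiv), THF, −78 °C; then 14, −78 to 0 °C; 1 M HCl quench
Reagents that add atoms: none
Why: Bromine–lithium exchange at −78 °C is much faster than benzylic deprotonation, and the Weinreb ketone synthesis stops at the chelated adduct 16, so only the ketone should appear on acidic work-up.

Step 10
Reactants: 17 1-[2,4-bis(benzyloxy)-5-methoxyphenyl]-2-methoxyethan-1-one; 6 6-(benzyloxy)-2-bromo-3,4-dimethoxybenzaldehyde
Product: 19 3-[6-(benzyloxy)-2-bromo-3,4-dimethoxyphenyl]-1-[2,4-bis(benzyloxy)-5-methoxyphenyl]-3-hydroxy-2-methoxypropan-1-one (racemic syn/anti mixture), via lithium enolate 18 (not isolated)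
Conditions: LiHMDS (1.1 equiv), THF, −78 °C; then 6, −78 °C; AcOH quench at −78 °C
Reagents that add atoms: none
Why: Directed crossed aldol addition of a preformed, methoxy-chelated (Z)-lithium enolate to a non-enolisable aldehyde, quenched cold to forestall retro-aldol, in which the two new stereocentres form without control as a racemic syn/anti mixture that is harmless because both are erased in steps 11 and 12.

Step 11
Reactants: 19 3-[6-(benzyloxy)-2-bromo-3,4-dimethoxyphenyl]-1-[2,4-bis(benzyloxy)-5-methoxyphenyl]-3-hydroxy-2-methoxypropan-1-one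
Product: 20 1-[6-(benzyloxy)-2-bromo-3,4-dimethoxyphenyl]-3-[2,4-bis(benzyloxy)-5-methoxyphenyl]-2-methoxypropane-1,3-dione
Conditions: Dess–Martin periodinane (1.3 equiv), CH2Cl2, 0 °C to rt
Reagents that add atoms: none
Why: Dess–Martin oxidation should convert the hindered benzylic β-hydroxy ketone into the 1,3-diketone under neutral, base-free conditions that avoid retro-aldol cleavage and leave the aryl bromide and benzyl ethers untouched, the one remaining centre (C2) being enolisable and therefore stereochemically irrelevant.

Step 12
Reactants: 20 1-[6-(benzyloxy)-2-bromo-3,4-dimethoxyphenyl]-3-[2,4-bis(benzyloxy)-5-methoxyphenyl]-2-methoxypropane-1,3-dione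
Product: 22 5,2',4'-tris(benzyloxy)-3,7,8,5'-tetramethoxyflavone, via caesium enolate 21 (not isolated)
Conditions: CuI (20 mol %), 1,10-phenanthroline (40 mol %), Cs2CO3 (1.5 equiv), 4 Å MS, 1,4-dioxane, 105 °C, Ar
Reagents that add atoms: none
Why: Cs2CO3 turns 20 into the delocalised enolate 21, whose oxygen on the B-ring side binds Cu(I)·phenanthroline; oxidative addition of the nearby C8a–Br bond, held close by the C4 carbonyl, and C–O reductive elimination from the Cu(III) metallacycle then forge O1–C8a. The closest known chemistry is the Ullmann-type copper-catalysed intramolecular O-arylation of 1-(2-haloaryl)-1,3-diketones to chromones and flavones, a relative of the copper-catalysed closure of 2-haloaryl ketones to benzofurans. The one ring formed, pyranone ring C (O1–C2–C3–C4–C4a–C8a), closes in a six-membered exo mode at the sp2 carbon C8a, with the departing bromide outside the ring. No stereocentre is created, and the labile centre C2 of 20 (flavone C3) becomes sp2. The step needs O- over C-arylation and a single site on ring A: arylation at the central carbon or at the other enolate oxygen would give a four-membered ring, only C8a carries a halogen, and O5 is capped as its benzyl ether, so the 5,7,8 pattern cannot slip to 5,6,7. All other phenols are benzylated, so no competing aryl ether can form.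

Step 13
Reactants: 22 5,2',4'-tris(benzyloxy)-3,7,8,5'-tetramethoxyflavone
Product: 23 5,2',4'-trihydroxy-3,7,8,5'-tetramethoxyflavone
Conditions: H2 (1 atm), 10 % Pd/C, EtOAc–MeOH, rt
Reagents that add atoms: none
Why: Heterogeneous catalytic hydrogenolysis cleaves the three benzylic C–O bonds at 1 atm, while the methyl ethers and the tetrasubstituted, vinylogous-ester C2=C3 bond of the flavone should not be reduced under these conditions.

Compound list
1 | 3-bromo-4,5-dimethoxybenzaldehyde | COc1cc(C=O)cc(Br)c1OC | starting material
2 | 3-bromo-4,5-dimethoxyphenyl formate | COc1cc(OC=O)cc(Br)c1OC | intermediate (not isolated)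
3 | 3-bromo-4,5-dimethoxyphenol | COc1cc(O)cc(Br)c1OC | intermediate
4 | 5-(benzyloxy)-1-bromo-2,3-dimethoxybenzene | COc1cc(OCc2ccccc2)cc(Br)c1OC | intermediate
5 | {[6-(benzyloxy)-2-bromo-3,4-dimethoxyphenyl]methylidene}dimethylammonium dichlorophosphate | COc1cc(OCc2ccccc2)c(C=[N+](C)C)c(Br)c1OC.[O-]P(=O)(Cl)Cl | intermediate (not isolated)
6 | 6-(benzyloxy)-2-bromo-3,4-dimethoxybenzaldehyde | COc1cc(OCc2ccccc2)c(C=O)c(Br)c1OC | intermediate
7 | 2,4-dihydroxybenzaldehyde | O=Cc1ccc(O)cc1O | starting material
8 | 2,4-bis(benzyloxy)benzaldehyde | O=Cc1ccc(OCc2ccccc2)cc1OCc1ccccc1 | intermediate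
9 | 2,4-bis(benzyloxy)phenyl formate | O=COc1ccc(OCc2ccccc2)cc1OCc1ccccc1 | intermediate (not isolated)
10 | 2,4-bis(benzyloxy)phenol | Oc1ccc(OCc2ccccc2)cc1OCc1ccccc1 | intermediate
11 | 2,4-bis(benzyloxy)-1-methoxybenzene | COc1ccc(OCc2ccccc2)cc1OCc1ccccc1 | intermediate
12 | 1,5-bis(benzyloxy)-2-bromo-4-methoxybenzene | COc1cc(Br)c(OCc2ccccc2)cc1OCc1ccccc1 | intermediate
13 | methoxyacetyl chloride | COCC(=O)Cl | starting material
14 | N,2-dimethoxy-N-methylacetamide | COCC(=O)N(C)OC | intermediate
15 | [2,4-bis(benzyloxy)-5-methoxyphenyl]lithium | [Li]c1cc(OC)c(OCc2ccccc2)cc1OCc1ccccc1 | intermediate (not isolated)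
16 | lithium 1-[2,4-bis(benzyloxy)-5-methoxyphenyl]-2-methoxy-1-[methoxy(methyl)amino]ethan-1-olate (racemic) | [Li+].COCC([O-])(N(C)OC)c1cc(OC)c(OCc2ccccc2)cc1OCc1ccccc1 | intermediate (not isolated)
17 | 1-[2,4-bis(benzyloxy)-5-methoxyphenyl]-2-methoxyethan-1-one | COCC(=O)c1cc(OC)c(OCc2ccccc2)cc1OCc1ccccc1 | intermediate
18 | lithium (Z)-1-[2,4-bis(benzyloxy)-5-methoxyphenyl]-2-methoxyethen-1-olate | [Li+].CO/C=C(\[O-])c1cc(OC)c(OCc2ccccc2)cc1OCc1ccccc1 | intermediate (not isolated)
19 | 3-[6-(benzyloxy)-2-bromo-3,4-dimethoxyphenyl]-1-[2,4-bis(benzyloxy)-5-methoxyphenyl]-3-hydroxy-2-methoxypropan-1-one (racemic syn/anti mixture, no configuration assigned) | COC(C(O)c1c(Br)c(OC)c(OC)cc1OCc1ccccc1)C(=O)c1cc(OC)c(OCc2ccccc2)cc1OCc1ccccc1 | intermediate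
20 | 1-[6-(benzyloxy)-2-bromo-3,4-dimethoxyphenyl]-3-[2,4-bis(benzyloxy)-5-methoxyphenyl]-2-methoxypropane-1,3-dione (racemic, labile at C2) | COC(C(=O)c1c(Br)c(OC)c(OC)cc1OCc1ccccc1)C(=O)c1cc(OC)c(OCc2ccccc2)cc1OCc1ccccc1 | intermediate
21 | caesium enolate of 20 (delocalised; drawn with the charge on the B-ring-side oxygen) | [Cs+].COC(C(=O)c1c(Br)c(OC)c(OC)cc1OCc1ccccc1)=C([O-])c1cc(OC)c(OCc2ccccc2)cc1OCc1ccccc1 | intermediate (not isolated)
22 | 5,2',4'-tris(benzyloxy)-3,7,8,5'-tetramethoxyflavone | COc1cc(-c2oc3c(OC)c(OC)cc(OCc4ccccc4)c3c(=O)c2OC)c(OCc2ccccc2)cc1OCc1ccccc1 | intermediate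
23 | 5,2',4'-trihydroxy-3,7,8,5'-tetramethoxyflavone | COc1cc(-c2oc3c(OC)c(OC)cc(O)c3c(=O)c2OC)c(O)cc1O | target

Total step count: 13
Longest linear sequence: 9 steps (4, 5, 6, 7, 9, 10, 11, 12, 13)

Steps most likely to fail

**Step 12.**
- What may go wrong: copper may insert only slowly into a C–Br bond that is flanked on both sides and sits on an electron-rich ring. During prolonged heating the enolate can suffer retro-Claisen cleavage by adventitious water, or the bromine can be lost reductively.
- Fallback, from 20 back to 22: the halogen is first exchanged for oxygen, and the ring is then closed by condensation instead of by C–O coupling. Palladium-catalysed hydroxylation of 20 (Pd(OAc)2, tBuBrettPhos, B(OH)3 as hydroxide source, Cs2CO3, NMP, 80 °C) should give 1-[6-(benzyloxy)-2-hydroxy-3,4-dimethoxyphenyl]-3-[2,4-bis(benzyloxy)-5-methoxyphenyl]-2-methoxypropane-1,3-dione F1. Acid-catalysed cyclodehydration (cat. p-TsOH, toluene, 80 °C), the classical closing move of Baker–Venkataraman flavone syntheses, should then lead to 22. O5 is still benzylated, so only the new hydroxyl can attack the B-ring carbonyl and the 5,7,8 pattern is kept.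

**Step 10.**
- What may go wrong: the aldol equilibrium may be unfavourable. The aldehyde carbonyl is flanked by two ortho substituents and deactivated by ortho and para oxygen donors, so addition may stall or revert during warming and work-up.
- Fallback, from 6 (with enolate 18 made from 17 as before) back to 20, bypassing 19 and step 11: the electrophile is raised in oxidation level so that C3–C4 is made by an irreversible acylation. Pinnick oxidation of 6 (NaClO2, NaH2PO4, 2-methyl-2-butene, t-BuOH–H2O) should give 6-(benzyloxy)-2-bromo-3,4-dimethoxybenzoic acid F2. Oxalyl chloride with catalytic DMF in CH2Cl2 should convert it into 6-(benzyloxy)-2-bromo-3,4-dimethoxybenzoyl chloride F3. Adding F3 to two equivalents of 18 in THF at −78 °C (crossed Claisen-type C-acylation, the second equivalent taking up the acidic proton of the product) should deliver 20 directly.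

**Step 3.**
- What may go wrong: site selectivity may be poor, with attack at the carbon between the two alkoxy groups, and the benzyl group may be lost under acid at the temperature the deactivated ring requires.
- Fallback, from 1 back to 6, bypassing 2–5: the position of the future formyl group is marked by a halogen before the phenol is unmasked.
  - Iodination of 1 (NIS, CF3CO2H, MeCN) should take the carbon para to the 5-methoxyl and next to bromine, the site at which this ring type is known to accept a second halogen. This gives 3-bromo-2-iodo-4,5-dimethoxybenzaldehyde F4.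
  - Baeyer–Villiger oxidation (mCPBA) gives 3-bromo-2-iodo-4,5-dimethoxyphenyl formate F5, and methanolysis gives 3-bromo-2-iodo-4,5-dimethoxyphenol F6.
  - Benzylation (BnBr, K2CO3, DMF) gives 1-(benzyloxy)-3-bromo-2-iodo-4,5-dimethoxybenzene F7.
  - Iodine–magnesium exchange with i-PrMgCl·LiCl at −40 °C is far faster at iodine than at bromine and cold enough to keep the ortho-bromoaryl metal from collapsing to an aryne. It gives [2-(benzyloxy)-6-bromo-4,5-dimethoxyphenyl]magnesium chloride F8, which is formylated with DMF to give 6.

Further compounds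
F1 | step 12 | 1-[6-(benzyloxy)-2-hydroxy-3,4-dimethoxyphenyl]-3-[2,4-bis(benzyloxy)-5-methoxyphenyl]-2-methoxypropane-1,3-dione | COC(C(=O)c1c(O)c(OC)c(OC)cc1OCc1ccccc1)C(=O)c1cc(OC)c(OCc2ccccc2)cc1OCc1ccccc1
F2 | step 10 | 6-(benzyloxy)-2-bromo-3,4-dimethoxybenzoic acid | COc1cc(OCc2ccccc2)c(C(=O)O)c(Br)c1OC
F3 | step 10 | 6-(benzyloxy)-2-bromo-3,4-dimethoxybenzoyl chloride | COc1cc(OCc2ccccc2)c(C(=O)Cl)c(Br)c1OC
F4 | step 3 | 3-bromo-2-iodo-4,5-dimethoxybenzaldehyde | COc1cc(C=O)c(I)c(Br)c1OC
F5 | step 3 | 3-bromo-2-iodo-4,5-dimethoxyphenyl formate | COc1cc(OC=O)c(I)c(Br)c1OC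
F6 | step 3 | 3-bromo-2-iodo-4,5-dimethoxyphenol | COc1cc(O)c(I)c(Br)c1OC
F7 | step 3 | 1-(benzyloxy)-3-bromo-2-iodo-4,5-dimethoxybenzene | COc1cc(OCc2ccccc2)c(I)c(Br)c1OC
F8 | step 3 | [2-(benzyloxy)-6-bromo-4,5-dimethoxyphenyl]magnesium chloride | COc1cc(OCc2ccccc2)c([Mg]Cl)c(Br)c1OC
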